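**Retrosynthetic overview**

- The target comes from its tert-butyl ester; the only ring (14-membered) is closed at C9–C10 by a nickel-electrocatalytic coupling of a (Z)-alkenyl iodide with a terminal epoxide.
- The open-chain ester comes from an Evans–Tishchenko union of a C1–C9 enal with a C10–C20 β-hydroxy ketone epoxide; this makes the O13–C1 ester and sets C15 1,3-anti to C13.
- The C1–C9 enal comes from 1-methoxycyclohexa-1,4-diene: ozonolysis (C5=C6 Z), Masamune homologation, E-enol triflate then Reformatsky–Negishi coupling (C2=C3), Stork–Zhao iodo-olefination (C8=C9).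
- The C10–C20 piece comes from tert-butyl (3R,5S)-6-chloro-3,5-dihydroxyhexanoate (C11 and C13 bought) and an alkyllithium made from but-3-yn-1-ol (carboalumination/benzylation sets C18=C19).

Assumption: in names and explanations the chain carbons are labelled C1 (lactone carbonyl) to C20 (benzylic CH2), O13 is the lactone oxygen, and "the arm" is the CH2CO2H branch on C3.

**Route**

Step 1
Reactants: 1 1-methoxycyclohexa-1,4-diene
Product: 3 methyl (3Z)-6,6-dimethoxyhex-3-enoate, via methyl (3Z)-6-oxohex-3-enoate 2 (not isolated)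
Conditions: O3 (1.0 equiv), CH2Cl2/MeOH (4:1), NaHCO3, −78 °C; Me2S, −78 °C to rt; then HC(OMe)3, TsOH·H2O (cat.), 0 °C
Reagents that add atoms: ozone ([O-][O+]=O); trimethyl orthoformate (COC(OC)OC)
Why: Ozone cleaves only the electron-rich enol-ether double bond (chemoselective ozonolysis), so the ring's cis C=C becomes the C5=C6 Z olefin flanked by an ester (C3) and an aldehyde (C8), and the labile β,γ-unsaturated aldehyde is masked at once by acid-catalysed acetalisation.

Step 2
Reactants: 3 methyl (3Z)-6,6-dimethoxyhex-3-enoate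
Product: 4 (3Z)-6,6-dimethoxyhex-3-enoic acid
Conditions: LiOH·H2O, THF/H2O (3:1), 0 °C to rt; then cold 0.5 M HCl to pH 4
Reagents that add atoms: lithium hydroxide ([Li+].[OH-])
Why: Saponification of an unhindered methyl ester, in which hydroxide attacks the carbonyl faster than it enolises the skipped ester and the acetal is base-stable.

Step 3
Reactants: 4 (3Z)-6,6-dimethoxyhex-3-enoic acid
Product: 6 methyl (5Z)-8,8-dimethoxy-3-oxooct-5-enoate, via acyl imidazolide 5 (not isolated)
Conditions: CDI, THF, rt; then MeO2CCH2CO2K, MgCl2, Et3N, THF/MeCN, rt, 14 h; dilute HCl work-up (pH 4)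
Reagents that add atoms: potassium methyl malonate ([K+].[O-]C(=O)CC(=O)OC)
Why: Masamune–Claisen homologation, in which the acyl imidazolide acylates the magnesium enolate of the malonate half-ester and the adduct decarboxylates, giving the β-keto ester (C1–C3) without strong base so that the Z olefin and the acetal survive.

Step 4
Reactants: 6 methyl (5Z)-8,8-dimethoxy-3-oxooct-5-enoate
Product: 7 methyl (2E,5Z)-8,8-dimethoxy-3-(trifluoromethylsulfonyloxy)octa-2,5-dienoate
Conditions: Tf2O, 25% aq. Me4NOH, toluene, 5 °C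
Reagents that add atoms: trifluoromethanesulfonic anhydride (O=S(=O)(OS(=O)(=O)C(F)(F)F)C(F)(F)F)
Why: Stereoselective enol triflation of a β-keto ester under biphasic conditions, where the non-chelating tetramethylammonium counter-ion leads to the E triflate (OTf trans to the ester) and so places C4 cis to C1 as the macrocycle requires.

Step 5
Reactants: 7 methyl (2E,5Z)-8,8-dimethoxy-3-(trifluoromethylsulfonyloxy)octa-2,5-dienoate
Product: 8 (2E,5Z)-1-hydroxy-8,8-dimethoxyocta-2,5-dien-3-yl trifluoromethanesulfonate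
Conditions: i-Bu2AlH (2.3 equiv), CH2Cl2, −78 °C; aq. potassium sodium tartrate
Reagents that add atoms: none
Why: 1,2-Reduction of the enoate with i-Bu2AlH gives the allylic alcohol while the vinyl triflate and the acetal are inert, and it removes the conjugated ester before the acidic CH2CO2t-Bu arm is introduced.

Step 6
Reactants: 8 (2E,5Z)-1-hydroxy-8,8-dimethoxyocta-2,5-dien-3-yl trifluoromethanesulfonate
Product: 10 tert-butyl (3E,5Z)-3-(2-hydroxyethylidene)-8-oxooct-5-enoate, via dimethyl acetal 9 (not isolated)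
Conditions: BrZnCH2CO2t-Bu (2.5 equiv), Pd(PPh3)4 (5 mol%), THF, 50 °C; then 1 M HCl, THF, 0 °C to rt
Reagents that add atoms: (2-tert-butoxy-2-oxoethyl)zinc bromide (Br[Zn]CC(=O)OC(C)(C)C); water (O)
Why: Negishi coupling of the Reformatsky reagent with the vinyl triflate goes with retention, so the arm ends up trans to C1 and C4 stays cis to C1, and the acidic quench hydrolyses the dimethyl acetal to the C8 aldehyde.

Step 7
Reactants: 10 tert-butyl (3E,5Z)-3-(2-hydroxyethylidene)-8-oxooct-5-enoate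
Product: 11 tert-butyl (3E,5Z,8Z)-3-(2-hydroxyethylidene)-9-iododeca-5,8-dienoate
Conditions: [Ph3PEt]I (3 equiv), n-BuLi, THF, rt; I2, −78 °C; NaN(SiMe3)2, −78 to −20 °C; then 10, −78 to −20 °C
Reagents that add atoms: ethyltriphenylphosphonium iodide (CC[P+](c1ccccc1)(c1ccccc1)c1ccccc1.[I-]); iodine (II)
Why: Stork–Zhao-type Wittig olefination with the α-iodo ylide gives the trisubstituted alkenyl iodide with iodine cis to C7 (Z) under kinetic control at low temperature, the extra ylide covering the free hydroxyl.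

Step 8
Reactants: 11 tert-butyl (3E,5Z,8Z)-3-(2-hydroxyethylidene)-9-iododeca-5,8-dienoate
Product: 12 tert-butyl (3E,5Z,8Z)-9-iodo-3-(2-oxoethylidene)deca-5,8-dienoate
Conditions: MnO2 (20 equiv), CH2Cl2, rt
Reagents that add atoms: none
Why: MnO2 oxidises only the allylic alcohol (allylic oxidation) and leaves the C2=C3 geometry, the alkenyl iodide and the ester untouched.

Step 9
Reactants: 13 but-3-yn-1-ol
Product: 15 (3E)-3-methyl-5-phenylpent-3-en-1-ol, via alkenylalane 14 (not isolated)
Conditions: AlMe3 (3 equiv), Cp2ZrCl2 (25 mol%), CH2Cl2, 0 °C to rt; then BnBr, Pd(PPh3)4 (3 mol%), ZnCl2 (0.2 equiv), THF, rt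
Reagents that add atoms: trimethylaluminium (C[Al](C)C); benzyl bromide (BrCc1ccccc1)
Why: Zirconium-catalysed carboalumination (Negishi) adds methyl and aluminium syn across the alkyne with methyl on the internal carbon, and Pd-catalysed cross-coupling of the alkenylalane with benzyl bromide goes with retention, fixing the E C18=C19 olefin.

Step 10
Reactants: 15 (3E)-3-methyl-5-phenylpent-3-en-1-ol
Product: 16 [(2E)-5-iodo-3-methylpent-2-en-1-yl]benzene
Conditions: I2, PPh3, imidazole, CH2Cl2, 0 °C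
Reagents that add atoms: iodine (II)
Why: Appel-type iodination converts the primary alcohol into the iodide without touching the trisubstituted olefin.

Step 11
Reactants: 17 tert-butyl (3R,5S)-6-chloro-3,5-dihydroxyhexanoate
Product: 18 (4R,6S)-6-(chloromethyl)-4-hydroxyoxan-2-one
Conditions: CF3CO2H/CH2Cl2 (1:5), rt; evaporate from toluene
Reagents that add atoms: none
Why: Acidolysis of the tert-butyl ester followed by lactonisation of the 5-hydroxy acid ties O11 up as the lactone oxygen and leaves O13 as the only free hydroxyl, with no stereocentre touched.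

Step 12
Reactants: 16 [(2E)-5-iodo-3-methylpent-2-en-1-yl]benzene, 18 (4R,6S)-6-(chloromethyl)-4-hydroxyoxan-2-one
Product: 20 (2S,4R,9E)-1-chloro-2,4-dihydroxy-9-methyl-11-phenylundec-9-en-6-one, via alkyllithium 19 (not isolated)
Conditions: 16 (2.3 equiv), t-BuLi (4.6 equiv), Et2O, −78 °C; then 18, THF, −78 °C; aq. NH4Cl
Reagents that add atoms: none
Why: Lithium–iodine exchange gives the primary alkyllithium, which adds once to the δ-lactone because the tetrahedral lithium hemiketal is stable at −78 °C (one further equivalent is consumed by the free hydroxyl), giving the C15 ketone.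

Step 13
Reactants: 20 (2S,4R,9E)-1-chloro-2,4-dihydroxy-9-methyl-11-phenylundec-9-en-6-one
Product: 21 (2R,7E)-2-hydroxy-7-methyl-1-[(2S)-oxiran-2-yl]-9-phenylnon-7-en-4-one
Conditions: K2CO3, MeOH, 0 °C
Reagents that add atoms: none
Why: Intramolecular Williamson reaction of the C11 alkoxide (released from the ring–chain equilibrium of 20) with the adjacent chloride closes the terminal epoxide without breaking the C11–O bond, so the purchased configuration is kept, O11 is blocked and O13 stays free.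

Step 14
Reactants: 21 (2R,7E)-2-hydroxy-7-methyl-1-[(2S)-oxiran-2-yl]-9-phenylnon-7-en-4-one, 12 tert-butyl (3E,5Z,8Z)-9-iodo-3-(2-oxoethylidene)deca-5,8-dienoate
Product: 22 (2S,4R,7E)-4-hydroxy-7-methyl-1-[(2S)-oxiran-2-yl]-9-phenylnon-7-en-2-yl (2E,5Z,8Z)-3-(2-tert-butoxy-2-oxoethyl)-9-iododeca-2,5,8-trienoate
Conditions: SmI2 (30 mol%), 12 (1.5 equiv), THF, −10 °C
Reagents that add atoms: none
Why: Evans–Tishchenko reduction, in which O13 forms a samarium-bound hemiacetal with aldehyde 12 and transfers its hydride to the C15 ketone through a six-membered chair transition state on trivalent samarium, so C15–OH forms anti to O13 (15R, controlled by the purchased C13 centre) and the acyl group stays on O13.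

Step 15
Reactants: 22 (2S,4R,7E)-4-hydroxy-7-methyl-1-[(2S)-oxiran-2-yl]-9-phenylnon-7-en-2-yl (2E,5Z,8Z)-3-(2-tert-butoxy-2-oxoethyl)-9-iododeca-2,5,8-trienoate
Product: 24 tert-butyl 2-[(3E,6Z,9Z,12R,14S)-12-hydroxy-14-[(2R,5E)-2-hydroxy-5-methyl-7-phenylhept-5-en-1-yl]-10-methyl-2-oxo-1-oxacyclotetradeca-3,6,9-trien-4-yl]acetate, via iodohydrin seco ester 23 (not isolated)
Conditions: NiBr2(dme) (30 mol%), 4,4′-di-tert-butyl-2,2′-bipyridine (36 mol%), NaI (1 equiv), Et3N·HCl (1.2 equiv), n-Bu4NBF4 (0.1 M), DMA, undivided cell, Zn anode, reticulated vitreous carbon cathode, 2 mA constant current (about 2.2 F/mol), 25 °C; 22 added by syringe pump over 12 h (final 2 mM)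
Reagents that add atoms: none
Why: Proposed new method: a nickel-electrocatalytic, iodide-relayed ring closure in which iodide and the ammonium acid open the terminal epoxide at C10 to the iodohydrin, cathodically generated zerovalent nickel inserts into the alkenyl carbon–iodine bond with retention, monovalent nickel abstracts iodine from C10, and the tethered alkenylnickel captures the primary radical and reductively eliminates from trivalent nickel to form C9–C10 and the 14-membered ring, C11 keeping its configuration because its C–O bond is never broken; the closest known reaction type is the nickel-catalysed reductive cross-electrophile coupling of epoxides with aryl halides under iodide co-catalysis with a metal-powder reductant, which to my knowledge has not been shown under electrolysis with an alkenyl iodide as a macrocyclisation.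

Step 16
Reactants: 24 tert-butyl 2-[(3E,6Z,9Z,12R,14S)-12-hydroxy-14-[(2R,5E)-2-hydroxy-5-methyl-7-phenylhept-5-en-1-yl]-10-methyl-2-oxo-1-oxacyclotetradeca-3,6,9-trien-4-yl]acetate
Product: 26 2-[(3E,6Z,9Z,12R,14S)-12-hydroxy-14-[(2R,5E)-2-hydroxy-5-methyl-7-phenylhept-5-en-1-yl]-10-methyl-2-oxo-1-oxacyclotetradeca-3,6,9-trien-4-yl]acetic acid, via tris(trimethylsilyl) derivative 25 (not isolated)
Conditions: Me3SiOTf (5 equiv), 2,6-lutidine (8 equiv), CH2Cl2, 0 °C; then aq. citric acid (pH 3)/THF, 0 °C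
Reagents that add atoms: none
Why: Silyl triflate-mediated tert-butyl ester cleavage, in which Me3SiOTf converts the ester into the trimethylsilyl ester with loss of isobutene under buffered, non-protic conditions that spare the skipped triene and the lactone, and mild aqueous acid then hydrolyses the silyl ester and both silyl ethers.

**Compound list**

1 | 1-methoxycyclohexa-1,4-diene | COC1=CCC=CC1 | starting material
2 | methyl (3Z)-6-oxohex-3-enoate | COC(=O)C/C=C\CC=O | intermediate
3 | methyl (3Z)-6,6-dimethoxyhex-3-enoate | COC(=O)C/C=C\CC(OC)OC | intermediate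
4 | (3Z)-6,6-dimethoxyhex-3-enoic acid | OC(=O)C/C=C\CC(OC)OC | intermediate
5 | acyl imidazolide: 1-[(3Z)-6,6-dimethoxyhex-3-enoyl]imidazole | O=C(C/C=C\CC(OC)OC)n1ccnc1 | intermediate
6 | methyl (5Z)-8,8-dimethoxy-3-oxooct-5-enoate | COC(=O)CC(=O)C/C=C\CC(OC)OC | intermediate
7 | methyl (2E,5Z)-8,8-dimethoxy-3-(trifluoromethylsulfonyloxy)octa-2,5-dienoate (OTf trans to CO2Me) | COC(=O)/C=C(/OS(=O)(=O)C(F)(F)F)C/C=C\CC(OC)OC | intermediate
8 | (2E,5Z)-1-hydroxy-8,8-dimethoxyocta-2,5-dien-3-yl trifluoromethanesulfonate | OC/C=C(/OS(=O)(=O)C(F)(F)F)C/C=C\CC(OC)OC | intermediate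
9 | dimethyl acetal: tert-butyl (3E,5Z)-3-(2-hydroxyethylidene)-8,8-dimethoxyoct-5-enoate | OC/C=C(\C/C=C\CC(OC)OC)CC(=O)OC(C)(C)C | intermediate
10 | tert-butyl (3E,5Z)-3-(2-hydroxyethylidene)-8-oxooct-5-enoate (CH2OH cis to the C4 chain) | OC/C=C(\C/C=C\CC=O)CC(=O)OC(C)(C)C | intermediate
11 | tert-butyl (3E,5Z,8Z)-3-(2-hydroxyethylidene)-9-iododeca-5,8-dienoate (iodine cis to C7) | OC/C=C(\C/C=C\C/C=C(/C)I)CC(=O)OC(C)(C)C | intermediate
12 | tert-butyl (3E,5Z,8Z)-9-iodo-3-(2-oxoethylidene)deca-5,8-dienoate (C1–C9 enal) | O=C/C=C(\C/C=C\C/C=C(/C)I)CC(=O)OC(C)(C)C | intermediate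
13 | but-3-yn-1-ol | C#CCCO | starting material
14 | alkenylalane: dimethylaluminium (3E)-4-(dimethylalumanyl)-3-methylbut-3-en-1-olate | C[Al](C)OCC/C(C)=C/[Al](C)C | intermediate
15 | (3E)-3-methyl-5-phenylpent-3-en-1-ol | OCC/C(C)=C/Cc1ccccc1 | intermediate
16 | [(2E)-5-iodo-3-methylpent-2-en-1-yl]benzene | ICC/C(C)=C/Cc1ccccc1 | intermediate
17 | tert-butyl (3R,5S)-6-chloro-3,5-dihydroxyhexanoate | CC(C)(C)OC(=O)C[C@H](O)C[C@H](O)CCl | starting material
18 | (4R,6S)-6-(chloromethyl)-4-hydroxyoxan-2-one | O=C1C[C@H](O)C[C@@H](CCl)O1 | intermediate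
19 | alkyllithium: [(3E)-3-methyl-5-phenylpent-3-en-1-yl]lithium | [Li]CC/C(C)=C/Cc1ccccc1 | intermediate
20 | (2S,4R,9E)-1-chloro-2,4-dihydroxy-9-methyl-11-phenylundec-9-en-6-one | ClC[C@@H](O)C[C@@H](O)CC(=O)CC/C(C)=C/Cc1ccccc1 | intermediate
21 | (2R,7E)-2-hydroxy-7-methyl-1-[(2S)-oxiran-2-yl]-9-phenylnon-7-en-4-one | C1O[C@H]1C[C@@H](O)CC(=O)CC/C(C)=C/Cc2ccccc2 | intermediate
22 | (2S,4R,7E)-4-hydroxy-7-methyl-1-[(2S)-oxiran-2-yl]-9-phenylnon-7-en-2-yl (2E,5Z,8Z)-3-(2-tert-butoxy-2-oxoethyl)-9-iododeca-2,5,8-trienoate | CC(C)(C)OC(=O)C/C(C/C=C\C/C=C(/C)I)=C/C(=O)O[C@H](C[C@H]1CO1)C[C@H](O)CC/C(C)=C/Cc2ccccc2 | intermediate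
23 | iodohydrin seco ester: (2S,4S,6R,9E)-2,6-dihydroxy-1-iodo-9-methyl-11-phenylundec-9-en-4-yl (2E,5Z,8Z)-3-(2-tert-butoxy-2-oxoethyl)-9-iododeca-2,5,8-trienoate | CC(C)(C)OC(=O)C/C(C/C=C\C/C=C(/C)I)=C/C(=O)O[C@H](C[C@H](O)CI)C[C@H](O)CC/C(C)=C/Cc2ccccc2 | intermediate
24 | tert-butyl 2-[(3E,6Z,9Z,12R,14S)-12-hydroxy-14-[(2R,5E)-2-hydroxy-5-methyl-7-phenylhept-5-en-1-yl]-10-methyl-2-oxo-1-oxacyclotetradeca-3,6,9-trien-4-yl]acetate | C/C1=C/C/C=C\C/C(CC(=O)OC(C)(C)C)=C\C(=O)O[C@@H](C[C@H](O)CC/C(C)=C/Cc2ccccc2)C[C@H](O)C1 | intermediate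
25 | tris(trimethylsilyl) derivative: trimethylsilyl ester and 11,15-bis(trimethylsilyl) ether of 26 | C/C1=C/C/C=C\C/C(CC(=O)O[Si](C)(C)C)=C\C(=O)O[C@@H](C[C@H](O[Si](C)(C)C)CC/C(C)=C/Cc2ccccc2)C[C@H](O[Si](C)(C)C)C1 | intermediate
26 | 2-[(3E,6Z,9Z,12R,14S)-12-hydroxy-14-[(2R,5E)-2-hydroxy-5-methyl-7-phenylhept-5-en-1-yl]-10-methyl-2-oxo-1-oxacyclotetradeca-3,6,9-trien-4-yl]acetic acid (CNP0194630.2) | C/C1=C/C/C=C\C/C(CC(=O)O)=C\C(=O)O[C@@H](C[C@H](O)CC/C(C)=C/Cc2ccccc2)C[C@H](O)C1 | target

**Step count and risks**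

Total: 16 steps. Longest linear sequence: 11 steps (1 to 26 through steps 1–8 and 14–16); the C10–C20 branch (steps 9–13) is 5 steps.

The three steps most likely to fail:

1. Step 15, the new ring closure. The primary radical must find the nickel centre on its own chain; dimerisation, hydrodehalogenation at C9 or C10, and acyl shift from O13 to the new O11 are the likely losses. Fallback with known chemistry, setting out from 21 and 11 and coming back at 24: LiI/AcOH in THF opens epoxide 21 to the iodohydrin (2S,4R,9E)-2,4-dihydroxy-1-iodo-9-methyl-11-phenylundec-9-en-6-one F1. The ordinary intermolecular nickel-catalysed reductive cross-electrophile coupling of an alkyl iodide with an alkenyl iodide (NiBr2(dme), 4,4′-di-tert-butyl-2,2′-bipyridine, Mn powder, DMA, no electrolysis, 0.1 M) then joins F1 and 11 at C9–C10 to give the open-chain triol ketone F2. MnO2 oxidises its allylic alcohol to the hydroxy enal F3. A SmI2-catalysed intramolecular Evans–Tishchenko reaction at high dilution, a known way of closing macrolactones, then forms the O13–C1 ester and the C15 carbinol in one step and gives 24; only O13 is β to the ketone, so O11 stays free.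

2. Step 14, the Evans–Tishchenko coupling with a conjugated, γ-acidic enal. Hydride transfer from an enal hemiacetal is slower than from a saturated one, the enal can lose its C2=C3 geometry through its dienolate, and samarium iodide species may open the epoxide. Fallback, setting out from 21 and 12 and coming back at 22: Evans–Tishchenko reduction of 21 with acetaldehyde (SmI2 cat.) gives the C13 acetate F4 with the same 13,15-anti relationship. TESCl/imidazole gives the C15 silyl ether F5, and K2CO3/MeOH removes the acetate to give the C13 alcohol F6. Separately, Pinnick oxidation (NaClO2, NaH2PO4, 2-methylbut-2-ene) of 12 gives the acid F7. Yamaguchi esterification of F6 with F7 gives the silyl-protected ester F8, and AcOH/THF/H2O removes the silyl group to give 22.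

3. Step 7, the iodo-olefination of a base-sensitive skipped aldehyde that carries a free hydroxyl; yields of this reaction are modest even on simple aldehydes. Fallback, setting out from 10 and coming back at 11: TBSCl/imidazole gives the silyl ether F9. CBr4/PPh3 (Corey–Fuchs dibromo-olefination) gives the dibromoalkene F10. Trans-selective Negishi monomethylation (MeZnCl, Pd(DPEphos)Cl2) gives the (Z)-bromoalkene F11. Copper-catalysed halide exchange with retention (NaI, CuI cat., N,N′-dimethylethylenediamine, dioxane, 110 °C) gives the (Z)-iodoalkene F12, and AcOH/THF/H2O removes the silyl group to give 11.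

**Further compounds**

F1 | step 15 | iodohydrin: (2S,4R,9E)-2,4-dihydroxy-1-iodo-9-methyl-11-phenylundec-9-en-6-one | IC[C@@H](O)C[C@@H](O)CC(=O)CC/C(C)=C/Cc1ccccc1
F2 | step 15 | open-chain triol ketone: tert-butyl (3E,5Z,8Z,11R,13R,18E)-11,13-dihydroxy-3-(2-hydroxyethylidene)-9,18-dimethyl-15-oxo-20-phenylicosa-5,8,18-trienoate | OC/C=C(\C/C=C\C/C=C(/C)C[C@@H](O)C[C@@H](O)CC(=O)CC/C(C)=C/Cc1ccccc1)CC(=O)OC(C)(C)C
F3 | step 15 | hydroxy enal: tert-butyl (3E,5Z,8Z,11R,13R,18E)-11,13-dihydroxy-9,18-dimethyl-15-oxo-3-(2-oxoethylidene)-20-phenylicosa-5,8,18-trienoate | O=C/C=C(\C/C=C\C/C=C(/C)C[C@@H](O)C[C@@H](O)CC(=O)CC/C(C)=C/Cc1ccccc1)CC(=O)OC(C)(C)C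
F4 | step 14 | C13 acetate: (2S,4R,7E)-4-hydroxy-7-methyl-1-[(2S)-oxiran-2-yl]-9-phenylnon-7-en-2-yl acetate | CC(=O)O[C@H](C[C@H]1CO1)C[C@H](O)CC/C(C)=C/Cc2ccccc2
F5 | step 14 | C15 silyl ether: 15-O-triethylsilyl ether of F4 | CC(=O)O[C@H](C[C@H]1CO1)C[C@H](O[Si](CC)(CC)CC)CC/C(C)=C/Cc2ccccc2
F6 | step 14 | C13 alcohol: (7E)-7-methyl-1-[(2S)-oxiran-2-yl]-9-phenyl-4-(triethylsilyloxy)non-7-en-2-ol with the C13 and C15 configurations of 22 | O[C@H](C[C@H]1CO1)C[C@H](O[Si](CC)(CC)CC)CC/C(C)=C/Cc2ccccc2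
F7 | step 14 | acid: (2E,5Z,8Z)-3-(2-tert-butoxy-2-oxoethyl)-9-iododeca-2,5,8-trienoic acid | OC(=O)/C=C(\C/C=C\C/C=C(/C)I)CC(=O)OC(C)(C)C
F8 | step 14 | silyl-protected ester: 15-O-triethylsilyl ether of 22 | CC(C)(C)OC(=O)C/C(C/C=C\C/C=C(/C)I)=C/C(=O)O[C@H](C[C@H]1CO1)C[C@H](O[Si](CC)(CC)CC)CC/C(C)=C/Cc2ccccc2
F9 | step 7 | silyl ether: tert-butyl (3E,5Z)-3-[2-(tert-butyldimethylsilyloxy)ethylidene]-8-oxooct-5-enoate | CC(C)(C)[Si](C)(C)OC/C=C(\C/C=C\CC=O)CC(=O)OC(C)(C)C
F10 | step 7 | dibromoalkene: tert-butyl (3E,5Z)-9,9-dibromo-3-[2-(tert-butyldimethylsilyloxy)ethylidene]nona-5,8-dienoate | CC(C)(C)[Si](C)(C)OC/C=C(\C/C=C\CC=C(Br)Br)CC(=O)OC(C)(C)C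
F11 | step 7 | (Z)-bromoalkene: tert-butyl (3E,5Z,8Z)-9-bromo-3-[2-(tert-butyldimethylsilyloxy)ethylidene]deca-5,8-dienoate | CC(C)(C)[Si](C)(C)OC/C=C(\C/C=C\C/C=C(/C)Br)CC(=O)OC(C)(C)C
F12 | step 7 | (Z)-iodoalkene: tert-butyl (3E,5Z,8Z)-3-[2-(tert-butyldimethylsilyloxy)ethylidene]-9-iododeca-5,8-dienoate | CC(C)(C)[Si](C)(C)OC/C=C(\C/C=C\C/C=C(/C)I)CC(=O)OC(C)(C)C
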